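## Structural features

The target is a C15 halogenated acetogenin built on an oxocane. With the chain numbered C1 (alkyne CH) to C15 (methyl), the ring oxygen joins C6 and C12 and the ring is O–C6–C7–C8–C9–C10–C11–C12. C6 carries the (E)-pent-2-en-4-ynyl chain (C1–C5) and C12 the 1-bromopropyl group (C13–C15); these two substituents are trans across the ring oxygen. There are six stereocentres (6S,7S,9S,10S,12R,13S). They fall into three adjacent pairs: C6/C7 (side chain and chlorine cis), C9/C10 (chlorine and acetate trans) and C12/C13 (ring carbon and exocyclic bromide, the pattern of an anti addition to an E-alkene). The fragile groups are the secondary bromide and chlorides (elimination, displacement with help from the ring oxygen), the acetate next to a trans chlorine (base would close an epoxide) and the terminal conjugated enyne. The real difficulty is the eight-membered ring itself, which closes poorly and invites transannular reactions, together with five heteroatom-bearing carbons that must be set on a flexible ring. The feature exploited is that C6 and C10 both carry oxygen and sit opposite each other, three atoms apart in either direction. The oxocane is therefore the perimeter of a cyclopenta[b]furan (furan ring O, C12, C11, C10, C6; carbocycle C6–C10) whose shared C6=C10 bond is an enol ether. Cutting that bond gives the ring without any medium-ring closure and leaves C6 as a lactone carbonyl and C10 as a ketone.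

## Logic of the disconnections

**C10 O–acyl and O–Si bonds (26 ⇒ 25 ⇒ 24).** The acetate of 26 is put on last, from 25, and 25 comes from 24 by O–Si cleavage. An acetate at C10 cannot pass the enolate, aluminium hydride and organolithium steps that come earlier, and a free C10 hydroxyl trans to the C9 chlorine closes to an epoxide under base. The oxygen is therefore carried as a bulky silyl ether. The demand is that desilylation be acidic and acetylation only weakly basic.

**C1≡C2 and C3=C4 (24 ⇒ 23 ⇒ 21 + 22).** The triple bond is cut back to the aldehyde of 23 (one-carbon homologation), and C3=C4 to the terminal alkene of 21 plus 22 (cross metathesis). This reduces the most delicate unit to an allyl group and sets the E geometry under thermodynamic control. The homologation must use a nucleophile that adds to C=O faster than it deprotonates C5 or attacks a halide.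

**C7–Cl (21 ⇒ 20 ⇒ 19).** The chloride is traced to the epimeric alcohol 20 (displacement with inversion), itself the deacylated form of 19. The C7 oxygen is wanted first because it directs the C5–C6 bond formation. The displacement must be SN2 and not assisted by the ring oxygen.

**C5–C6 (19 ⇒ 17 + 18).** The allyl group is cut from C6, leaving an oxocarbenium ion derived from 17 and the nucleophile 18. The gain is that the side chain is delivered to a lactone-derived carbon. The demand is 6,7-trans addition, met by participation of the C7 acetate, which is also trans to the C12 substituent.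

**C6–H and both acetates (17 ⇒ 15, via 16).** 17 is the reduced, doubly acetylated form of 15. The tetrahedral intermediate must be trapped before the eight-membered lactol can open to the hydroxy aldehyde.

**C7–O (15 ⇒ 14).** The C7 hydroxyl is removed to give the lactone enolate precursor 14. The demand is oxygen delivery to one face of the enolate, and trapping faster than attack of the enolate on the C9 chloride.

**C9–Cl (14 ⇒ 13 ⇒ 12).** The chloride is traced to the alcohol 13 of opposite configuration and on to the triethylsilyl ether 12. The cut is made at the lactone stage because the ring oxygen is then an ester oxygen and cannot form a transannular oxonium ion at C9. The demand is clean SN2 on a γ-hydroxy lactone that can also undergo acyl transfer.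

**C10–H and C10 O–Si (12 ⇒ 11 ⇒ 10).** The C10 silyl ether is cut to 11 and the carbinol to the ketone 10. This distinguishes C10 (acetate carbon) from C9 (chloride carbon) by oxidation level. Hydride must add anti to the C9 silyloxy group, under conditions that do not trigger β-elimination of the C12 carboxylate.

**C6=C10 reconnection (10 ⇒ 8, via 9).** The lactone carbonyl C6 and the ketone C10 are joined as a tetrasubstituted enol ether, which turns the eight-membered ring into two fused five-membered rings. The descriptors of 8 and 10 (9R,12R,13S) map atom for atom on 26, with C12 and C13 unchanged and C9 to be inverted once, so no structural correction is needed. The one change in design is the silyl group: triethylsilyl at C9, so that it can later be removed beside a tert-butyldimethylsilyl ether at C10. The forward step must cleave the enol ether alone and leave C9, C12 and C13 untouched.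

**C9–H and C9 O–Si (8 ⇒ 7 ⇒ 6).** The silyl ether is cut to the allylic alcohol 7 and this to the vinylogous ester 6. The demand is reagent-controlled 1,2-reduction, since C12 and C13 are too remote to direct it, and non-acidic handling of 7.

**O–C12 and C13–Br (6 ⇒ 4 + 5).** Both bonds are cut in one anti addition across the E-alkene of 4, with the enol oxygen as nucleophile and 5 as bromine source. Two stereocentres and the furan ring are gained from an achiral dione. The demand is 5-exo closure, attack on the alkene instead of the dione carbon, and catalyst control of the absolute sense.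

**C10–C11 (4 ⇒ 2 + 3; 2 ⇒ 1).** The allylic C–C bond is cut to the dione 3 and the activated allylic alcohol 2, made from 1. The demand is C-alkylation at the less substituted allyl terminus with retention of E geometry and no double alkylation.

## Other disconnections considered

**Alternative 1:** The cut runs through O–C12 and C11–C12 and re-forms O–C9. The oxocane shrinks to an oxolane, 2-[(2S,3S)-3-chloro-5-ethenyloxolan-2-yl]ethyl pivalate A2, plus 1-diazobutan-2-one A3. In the forward direction a divalent copper catalyst, Cu(CF3COCHCOCF3)2, would decompose A3. The ring oxygen of A2 would add to the carbenoid, and a [2,3] shift of the oxonium ylide across the C9 vinyl group would give the oxocene A1 with a Z C9=C10 bond.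
- In its favour: three ring atoms and the C11–C12 bond arrive in one step, C13–C15 come in convergently, and C6 and C7 (chlorine included) are set on a five-membered ring. On the C6/C7 pair and on convergence it is better than the chosen plan, which has to invert C7 late, next to the ring oxygen.
- Against it here: the ylide must form intermolecularly at an ether oxygen that is hindered and deactivated by the β-chlorine, in competition with cyclopropanation of the vinyl group, [1,2] shift and carbene dimerisation. C12 depends on chirality transfer through an oxonium centre of undefined configuration and then sits α to a ketone. C13 still needs reduction and bromination with inversion. The C9=C10 alkene must be turned into the trans chloride/acetate pair with regio- and face control on a ring whose ether oxygen can participate.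
- Comparison: structurally, the chosen plan has C9 and C10 differentiated from the start and takes C12/C13 from a single anti addition; A1 leaves both open. Mechanistically, a cycloaddition–cycloreversion at the only π bond is more predictable than carbene chemoselectivity. In step count the two are about equal: A1 should be reached in fewer steps than 10, but needs more afterwards.

**Alternative 2:** The cut is the C5–C6 bond together with re-formation of C6–C9. This leads back to a cis-fused photocycloadduct, 8-acetoxy-3-[(1R)-1-(4-methoxybenzyloxy)propyl]-2-oxabicyclo[4.2.0]octan-5-one A5, and to 18. In the forward direction a silyl triflate would activate the ketone, the ring oxygen would push out the C6–C9 bond to give an eight-membered oxocarbenium ion and a C9=C10 silyl enol ether, and 18 would add at C6 to give the oxocane A4.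
- In its favour: ring expansion and C5–C6 bond formation are one step, the C7 oxygen is already in place and its acetate should steer the allyl group trans, and C10 arrives as a masked ketone. On step economy around C5–C7 it is better than the chosen plan, and on the use of the C7 acetate as a directing group it is its equal.
- Against it here: the photocycloaddition must be regio- and face-selective. C13 is carried as an ether that has to be unmasked and brominated with inversion late, beside the enyne precursor. The C9 chlorine would enter by electrophilic chlorination α to the C10 carbonyl, where the centre is epimerisable and the C9/C10 relationship rests on substrate control of a later reduction.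
- Comparison: structurally, the chosen plan fixes C12/C13 in one early step and places the C9 chlorine by SN2 on a defined carbinol, which is safer than an α-chloro ketone. Mechanistically, both unveil the ring by cleaving the bond shared by two small rings and are equals in that respect. In step count A4 is probably two or three steps shorter after the key step, which is offset by the longer preparation of A5.

**Alternative 3:** The cut is the C6–O bond with oxygen removed from between C6 and C12. This gives the racemic anti aldol 2-(1-hydroxypropyl)cyclohept-4-en-1-one A7. In the forward direction a Baeyer–Villiger monooxygenase with O2 and NADPH would insert oxygen on the more substituted side of one enantiomer, with retention at C12, and give the lactone A6.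
- In its favour: A7 is only an aldol away from a simple cycloheptenone and needs no protecting group. The enzyme leaves the alkene alone where a peracid would epoxidise it. The product is a lactone, so the later C6/C7 chemistry is the same as in the chosen plan and the ring oxygen is deactivated during work at C9 and C10. On brevity of access to the ring it is better than the chosen plan; on downstream chemistry it is its equal.
- Against it here: a kinetic resolution discards half the material. Seven-membered ketones with an α-branch are poor substrates for this enzyme family and expansion to an eight-membered lactone is unfavourable. The Z alkene must become the trans chloride/acetate pair with no handle to tell C9 from C10. C13 needs a separate inversion to the bromide.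
- Comparison: structurally, the chosen plan has the advantage at C9/C10 and C12/C13. Mechanistically, enzymatic oxygen insertion is milder than ozonolysis but less certain to accept the substrate. In step count A6 could save three or four steps before the ring is in hand and lose about as many at C9, C10 and C13, so overall the two are about equal.

Key step: step 6

Assumption: of the two pseudo-enantiomeric cinchona amino-thiocarbamate catalysts, the one that delivers (12R,13S)-6 is used; the route does not depend on which it is.

## Route

Step 1
Reactants: 1 (E)-pent-2-en-1-ol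
Product: 2 methyl (E)-pent-2-en-1-yl carbonate
Conditions: ClCO2Me, pyridine, CH2Cl2, 0 °C
Reagents that add atoms: methyl chloroformate, COC(=O)Cl
Why: Acylation of a primary allylic alcohol with a chloroformate (carbonate formation); the E-alkene is untouched and the carbonate is the ionising group for step 2.

Step 2
Reactants: 2 methyl (E)-pent-2-en-1-yl carbonate; 3 cyclopentane-1,3-dione
Product: 4 2-[(E)-pent-2-en-1-yl]cyclopentane-1,3-dione
Conditions: Pd(PPh3)4 (3 mol %), 3 (1.5 equiv), THF, 23 °C
Reagents that add atoms: none
Why: Tsuji–Trost allylation: zerovalent palladium ionises 2 with loss of CO2, the methoxide formed deprotonates 3, and the soft enolate attacks the unsubstituted terminus of the syn π-allyl complex at carbon, giving the linear E product. The excess of 3 suppresses double allylation.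

Step 3
Reactants: 4 2-[(E)-pent-2-en-1-yl]cyclopentane-1,3-dione; 5 N-bromosuccinimide
Product: 6 (2R)-2-[(1S)-1-bromopropyl]-2,3,5,6-tetrahydro-4H-cyclopenta[b]furan-4-one
Conditions: NBS, cinchona amino-thiocarbamate catalyst (10 mol %), toluene/CHCl3, −60 °C
Reagents that add atoms: N-bromosuccinimide (5), O=C1CCC(=O)N1Br
Why: Lewis-base-catalysed asymmetric bromocyclisation of an olefinic 1,3-dione: the enol oxygen opens the bromiranium ion at C12 in the 5-exo mode, anti to bromine, so the E geometry fixes the C12/C13 relationship and the chiral catalyst the absolute sense (12R,13S). The catalyst also directs the bromine to the alkene and away from the dione carbon.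

Step 4
Reactants: 6 (2R)-2-[(1S)-1-bromopropyl]-2,3,5,6-tetrahydro-4H-cyclopenta[b]furan-4-one
Product: 7 (2R,4R)-2-[(1S)-1-bromopropyl]-3,4,5,6-tetrahydro-2H-cyclopenta[b]furan-4-ol
Conditions: (S)-2-methyl-CBS-oxazaborolidine (20 mol %), BH3·SMe2, THF, −30 °C; MeOH, then aq NaHCO3
Reagents that add atoms: none
Why: Corey–Bakshi–Shibata reduction: 1,2-hydride delivery to the vinylogous ester carbonyl, with the enol ether carbon as the large group, should set 9R under reagent control, C12 and C13 being too remote to interfere. The basic work-up protects the acid-labile 3-alkoxy allylic alcohol, which is used crude.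

Step 5
Reactants: 7 (2R,4R)-2-[(1S)-1-bromopropyl]-3,4,5,6-tetrahydro-2H-cyclopenta[b]furan-4-ol
Product: 8 (2R,4R)-2-[(1S)-1-bromopropyl]-4-(triethylsilyloxy)-3,4,5,6-tetrahydro-2H-cyclopenta[b]furan
Conditions: Et3SiCl, imidazole, DMF, 0 °C
Reagents that add atoms: chlorotriethylsilane, CC[Si](Cl)(CC)CC
Why: Silylation of a secondary allylic alcohol under basic conditions. Triethylsilyl is chosen so that it can later be cleaved in the presence of the tert-butyldimethylsilyl ether at C10.

Step 6
Reactants: 8 (2R,4R)-2-[(1S)-1-bromopropyl]-4-(triethylsilyloxy)-3,4,5,6-tetrahydro-2H-cyclopenta[b]furan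
Product: 10 (5R,8R)-8-[(1S)-1-bromopropyl]-5-(triethylsilyloxy)oxocane-2,6-dione, via primary ozonide 9 (not isolated)
Conditions: O3, CH2Cl2, −78 °C (Sudan Red 7B end point); then PPh3, −78 → 0 °C
Reagents that add atoms: ozone, [O-][O+]=O
Why: Ozone adds as a 1,3-dipole to the tetrasubstituted, electron-rich C6=C10 enol ether to give 9; cycloreversion breaks the C6–C10 σ bond and leaves C6 as the ester carbonyl and C10 as a carbonyl oxide, which PPh3 (directly or through the alkoxy ozonide) reduces to the ketone. The closest known reaction type is the oxidative cleavage of bicyclic enol ethers derived from 2-(2-hydroxyalkyl)cycloalkanones to medium-ring keto lactones. No ring-closing bond is made: the oxocane appears because the bond shared by the two five-membered rings is cut, so the mode of ring formation is a fragmentation-type expansion (5 + 5 → 8) with no cyclisation entropy to pay. No stereocentre is created, and C9, C12 and C13 are not part of the reacting system. The selectivity needed is cleavage of the enol ether alone; it is the only π bond and by far the most electron-rich site, and titration to the indicator end point keeps ozone away from ether C–H bonds. The second requirement is a neutral work-up, because 10 is a β-acyloxy ketone with an epimerisable α-silyloxy centre; PPh3 at low temperature meets it, and 10 is taken on without delay.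

Step 7
Reactants: 10 (5R,8R)-8-[(1S)-1-bromopropyl]-5-(triethylsilyloxy)oxocane-2,6-dione
Product: 11 (5R,6S,8R)-8-[(1S)-1-bromopropyl]-6-hydroxy-5-(triethylsilyloxy)oxocan-2-one
Conditions: LiBH(s-Bu)3, THF, −78 °C; AcOH, −78 °C
Reagents that add atoms: none
Why: Reduction of an α-silyloxy ketone with a bulky non-chelating hydride: polar Felkin–Anh addition anti to the C9 silyloxy group should give the 9,10-cis (10S) alcohol, and the ketone reacts far faster than the lactone. The cold acidic quench prevents E1cB loss of the C12 carboxylate and acyl transfer to the new alkoxide.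

Step 8
Reactants: 11 (5R,6S,8R)-8-[(1S)-1-bromopropyl]-6-hydroxy-5-(triethylsilyloxy)oxocan-2-one
Product: 12 (5R,6S,8R)-8-[(1S)-1-bromopropyl]-6-(tert-butyldimethylsilyloxy)-5-(triethylsilyloxy)oxocan-2-one
Conditions: t-BuMe2SiOTf, 2,6-lutidine, CH2Cl2, −78 °C
Reagents that add atoms: tert-butyldimethylsilyl triflate, CC(C)(C)[Si](C)(C)OS(=O)(=O)C(F)(F)F
Why: Silylation of a hindered secondary alcohol with a silyl triflate. The robust silyl ether blocks translactonisation and, unlike an acetate, survives the enolate, hydride and Lewis acid steps ahead without taking part in them.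

Step 9
Reactants: 12 (5R,6S,8R)-8-[(1S)-1-bromopropyl]-6-(tert-butyldimethylsilyloxy)-5-(triethylsilyloxy)oxocan-2-one
Product: 13 (5R,6S,8R)-8-[(1S)-1-bromopropyl]-6-(tert-butyldimethylsilyloxy)-5-hydroxyoxocan-2-one
Conditions: HF·pyridine, pyridine, THF, 0 °C
Reagents that add atoms: none
Why: Selective cleavage of a triethylsilyl ether beside a tert-butyldimethylsilyl ether (differential silyl lability). Buffered acidic fluoride avoids 1,2-silyl migration and base-induced acyl transfer to the freed C9 hydroxyl; 13 is used at once.

Step 10
Reactants: 13 (5R,6S,8R)-8-[(1S)-1-bromopropyl]-6-(tert-butyldimethylsilyloxy)-5-hydroxyoxocan-2-one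
Product: 14 (5S,6S,8R)-8-[(1S)-1-bromopropyl]-6-(tert-butyldimethylsilyloxy)-5-chlorooxocan-2-one
Conditions: (n-Oct)3P, CCl4, toluene, 60 °C
Reagents that add atoms: carbon tetrachloride, ClC(Cl)(Cl)Cl
Why: Appel-type chlorination: the C9 hydroxyl is activated as its alkoxyphosphonium group and displaced by chloride in an SN2 step with inversion (9R → 9S). On the lactone the ring oxygen is an ester oxygen and cannot form a transannular oxonium ion, and the cis C10 silyl ether cannot participate.

Step 11
Reactants: 14 (5S,6S,8R)-8-[(1S)-1-bromopropyl]-6-(tert-butyldimethylsilyloxy)-5-chlorooxocan-2-one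
Product: 15 (3R,5S,6S,8R)-8-[(1S)-1-bromopropyl]-6-(tert-butyldimethylsilyloxy)-5-chloro-3-hydroxyoxocan-2-one
Conditions: KN(SiMe3)2, THF, −78 °C; 2-(phenylsulfonyl)-3-phenyloxaziridine, −78 °C; AcOH
Reagents that add atoms: 2-(phenylsulfonyl)-3-phenyloxaziridine, O=S(=O)(c1ccccc1)N1OC1c1ccccc1
Why: Davis oxidation of the lactone potassium enolate: the oxaziridine transfers oxygen to C7, expected on the face opposite the bulky C10 silyloxy group (7R). Generating and trapping the enolate at −78 °C outruns intramolecular displacement of the C9 chloride.

Step 12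
Reactants: 15 (3R,5S,6S,8R)-8-[(1S)-1-bromopropyl]-6-(tert-butyldimethylsilyloxy)-5-chloro-3-hydroxyoxocan-2-one
Product: 17 (3R,5S,6S,8R)-8-[(1S)-1-bromopropyl]-6-(tert-butyldimethylsilyloxy)-5-chlorooxocane-2,3-diyl diacetate (both C2 epimers), via bis(diisobutylaluminium) lactolate 16 (not isolated)
Conditions: i-Bu2AlH (2.3 equiv), CH2Cl2, −78 °C; then pyridine, DMAP, Ac2O, −78 → 0 °C
Reagents that add atoms: acetic anhydride, CC(=O)OC(C)=O
Why: Reductive acetylation of a lactone: one hydride is consumed by the C7 hydroxyl and one adds to the carbonyl, and the chelated aluminium hemiacetal 16 is stable at −78 °C and is acetylated in the flask. This keeps the eight-membered lactol from opening to the hydroxy aldehyde, and the C7 oxygen is acetylated in the same operation.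

Step 13
Reactants: 17 (3R,5S,6S,8R)-8-[(1S)-1-bromopropyl]-6-(tert-butyldimethylsilyloxy)-5-chlorooxocane-2,3-diyl diacetate; 18 allyltrimethylsilane
Product: 19 (2S,3R,5S,6S,8R)-8-[(1S)-1-bromopropyl]-6-(tert-butyldimethylsilyloxy)-5-chloro-2-(prop-2-en-1-yl)oxocan-3-yl acetate
Conditions: allylSiMe3, BF3·OEt2, CH2Cl2, −78 → −30 °C
Reagents that add atoms: allyltrimethylsilane (18), C=CC[Si](C)(C)C
Why: Hosomi–Sakurai allylation of an oxocarbenium ion generated from an α-acetoxy ether: ionisation at C6 is assisted by the C7 acetate, and the bridged dioxolenium ion is opened by the allylsilane from the opposite face. This should give the 6,7-trans (6S) product, which is also trans to the C12 substituent; the bulky silyl ether at C10 is a poor transannular nucleophile.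

Step 14
Reactants: 19 (2S,3R,5S,6S,8R)-8-[(1S)-1-bromopropyl]-6-(tert-butyldimethylsilyloxy)-5-chloro-2-(prop-2-en-1-yl)oxocan-3-yl acetate
Product: 20 (2S,3R,5S,6S,8R)-8-[(1S)-1-bromopropyl]-6-(tert-butyldimethylsilyloxy)-5-chloro-2-(prop-2-en-1-yl)oxocan-3-ol
Conditions: K2CO3, MeOH, 0 °C
Reagents that add atoms: none
Why: Zemplén-type methanolysis of a secondary acetate. The C10 oxygen stays silylated, so no chlorohydrin is exposed, and the C7 alkoxide is cis to the C9 chlorine and cannot reach its back side.

Step 15
Reactants: 20 (2S,3R,5S,6S,8R)-8-[(1S)-1-bromopropyl]-6-(tert-butyldimethylsilyloxy)-5-chloro-2-(prop-2-en-1-yl)oxocan-3-ol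
Product: 21 (2S,3S,5S,6S,8R)-8-[(1S)-1-bromopropyl]-6-(tert-butyldimethylsilyloxy)-3,5-dichloro-2-(prop-2-en-1-yl)oxocane
Conditions: (n-Oct)3P, CCl4, toluene, 70 °C
Reagents that add atoms: carbon tetrachloride, ClC(Cl)(Cl)Cl
Why: Appel-type chlorination with inversion at C7 (7R alcohol → 7S chloride), the usual way to place halogen on the carbon next to the ring-oxygen-bearing carbon of medium-ring ethers. The trialkylphosphine in warm toluene favours SN2 displacement over elimination.

Step 16
Reactants: 21 (2S,3S,5S,6S,8R)-8-[(1S)-1-bromopropyl]-6-(tert-butyldimethylsilyloxy)-3,5-dichloro-2-(prop-2-en-1-yl)oxocane; 22 (E)-but-2-enal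
Product: 23 (E)-4-[(2S,3S,5S,6S,8R)-8-[(1S)-1-bromopropyl]-6-(tert-butyldimethylsilyloxy)-3,5-dichlorooxocan-2-yl]but-2-enal
Conditions: crotonaldehyde (5 equiv), second-generation Hoveyda–Grubbs catalyst (5 mol %), CH2Cl2, 40 °C
Reagents that add atoms: (E)-but-2-enal (22), C/C=C/C=O
Why: Olefin cross metathesis of a terminal alkene with an excess of an electron-poor partner. The conjugated enal should form as the E isomer under thermodynamic control and does not re-enter metathesis.

Step 17
Reactants: 23 (E)-4-[(2S,3S,5S,6S,8R)-8-[(1S)-1-bromopropyl]-6-(tert-butyldimethylsilyloxy)-3,5-dichlorooxocan-2-yl]but-2-enal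
Product: 24 (2S,3S,5S,6S,8R)-8-[(1S)-1-bromopropyl]-6-(tert-butyldimethylsilyloxy)-3,5-dichloro-2-[(E)-pent-2-en-4-yn-1-yl]oxocane
Conditions: Me3SiCHN2, n-BuLi, THF, −78 °C; then 23, −78 → 0 °C
Reagents that add atoms: trimethylsilyldiazomethane, C[Si](C)(C)C=[N+]=[N-]
Why: Colvin homologation: the lithiated diazo reagent adds to the aldehyde, Peterson-type elimination gives a diazoalkene, and the alkylidene carbene formed on loss of nitrogen undergoes a 1,2-hydrogen shift to the terminal alkyne with the E-alkene intact. Addition to C=O at −78 °C is faster than deprotonation at C5 or attack on a halide.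

Step 18
Reactants: 24 (2S,3S,5S,6S,8R)-8-[(1S)-1-bromopropyl]-6-(tert-butyldimethylsilyloxy)-3,5-dichloro-2-[(E)-pent-2-en-4-yn-1-yl]oxocane
Product: 25 (2R,4S,5S,7S,8S)-2-[(1S)-1-bromopropyl]-5,7-dichloro-8-[(E)-pent-2-en-4-yn-1-yl]oxocan-4-ol
Conditions: HF·pyridine, THF, 0 → 23 °C
Reagents that add atoms: none
Why: Acidic fluoride cleavage of a secondary silyl ether. Unlike basic fluoride it does not turn the freed trans chlorohydrin into an epoxide, and it leaves the terminal enyne alone.

Step 19
Reactants: 25 (2R,4S,5S,7S,8S)-2-[(1S)-1-bromopropyl]-5,7-dichloro-8-[(E)-pent-2-en-4-yn-1-yl]oxocan-4-ol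
Product: 26 (2R,4S,5S,7S,8S)-2-[(1S)-1-bromopropyl]-5,7-dichloro-8-[(E)-pent-2-en-4-yn-1-yl]oxocan-4-yl acetate
Conditions: Ac2O, pyridine, DMAP (cat.), CH2Cl2, 0 °C
Reagents that add atoms: acetic anhydride, CC(=O)OC(C)=O
Why: Acylation of a secondary alcohol under nucleophilic catalysis. Pyridine is too weak a base to close the chlorohydrin, and no stereocentre is touched.

## Compound list

1 | (E)-pent-2-en-1-ol | CC/C=C/CO | starting material
2 | methyl (E)-pent-2-en-1-yl carbonate | CC/C=C/COC(=O)OC | intermediate
3 | cyclopentane-1,3-dione | O=C1CCC(=O)C1 | starting material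
4 | 2-[(E)-pent-2-en-1-yl]cyclopentane-1,3-dione (largely enolised) | CC/C=C/CC1C(=O)CCC1=O | intermediate
5 | N-bromosuccinimide | O=C1CCC(=O)N1Br | starting material
6 | (2R)-2-[(1S)-1-bromopropyl]-2,3,5,6-tetrahydro-4H-cyclopenta[b]furan-4-one (12R,13S) | O1[C@@H]([C@@H](Br)CC)CC2=C1CCC2=O | intermediate
7 | (2R,4R)-2-[(1S)-1-bromopropyl]-3,4,5,6-tetrahydro-2H-cyclopenta[b]furan-4-ol (9R,12R,13S) | O1[C@@H]([C@@H](Br)CC)CC2=C1CC[C@H]2O | intermediate
8 | (2R,4R)-2-[(1S)-1-bromopropyl]-4-(triethylsilyloxy)-3,4,5,6-tetrahydro-2H-cyclopenta[b]furan (9R,12R,13S) | O1[C@@H]([C@@H](Br)CC)CC2=C1CC[C@H]2O[Si](CC)(CC)CC | intermediate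
9 | primary ozonide of 8 (1,2,3-trioxolane across C6–C10, either face) | O1[C@@H]([C@@H](Br)CC)CC23OOOC12CC[C@H]3O[Si](CC)(CC)CC | intermediate
10 | (5R,8R)-8-[(1S)-1-bromopropyl]-5-(triethylsilyloxy)oxocane-2,6-dione (9R,12R,13S) | O=C1CC[C@@H](O[Si](CC)(CC)CC)C(=O)C[C@H]([C@@H](Br)CC)O1 | intermediate
11 | (5R,6S,8R)-8-[(1S)-1-bromopropyl]-6-hydroxy-5-(triethylsilyloxy)oxocan-2-one (9R,10S,12R,13S) | O=C1CC[C@@H](O[Si](CC)(CC)CC)[C@@H](O)C[C@H]([C@@H](Br)CC)O1 | intermediate
12 | (5R,6S,8R)-8-[(1S)-1-bromopropyl]-6-(tert-butyldimethylsilyloxy)-5-(triethylsilyloxy)oxocan-2-one | O=C1CC[C@@H](O[Si](CC)(CC)CC)[C@@H](O[Si](C)(C)C(C)(C)C)C[C@H]([C@@H](Br)CC)O1 | intermediate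
13 | (5R,6S,8R)-8-[(1S)-1-bromopropyl]-6-(tert-butyldimethylsilyloxy)-5-hydroxyoxocan-2-one | O=C1CC[C@@H](O)[C@@H](O[Si](C)(C)C(C)(C)C)C[C@H]([C@@H](Br)CC)O1 | intermediate
14 | (5S,6S,8R)-8-[(1S)-1-bromopropyl]-6-(tert-butyldimethylsilyloxy)-5-chlorooxocan-2-one (9S,10S,12R,13S) | O=C1CC[C@H](Cl)[C@@H](O[Si](C)(C)C(C)(C)C)C[C@H]([C@@H](Br)CC)O1 | intermediate
15 | (3R,5S,6S,8R)-8-[(1S)-1-bromopropyl]-6-(tert-butyldimethylsilyloxy)-5-chloro-3-hydroxyoxocan-2-one (7R,9S,10S,12R,13S) | O=C1[C@H](O)C[C@H](Cl)[C@@H](O[Si](C)(C)C(C)(C)C)C[C@H]([C@@H](Br)CC)O1 | intermediate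
16 | bis(diisobutylaluminium) lactolate of 15 (O–Al at C6 and C7) | CC(C)C[Al](CC(C)C)OC1O[C@@H]([C@@H](Br)CC)C[C@H](O[Si](C)(C)C(C)(C)C)[C@@H](Cl)C[C@H]1O[Al](CC(C)C)CC(C)C | intermediate
17 | (3R,5S,6S,8R)-8-[(1S)-1-bromopropyl]-6-(tert-butyldimethylsilyloxy)-5-chlorooxocane-2,3-diyl diacetate (both C2 epimers) | CC(=O)OC1O[C@@H]([C@@H](Br)CC)C[C@H](O[Si](C)(C)C(C)(C)C)[C@@H](Cl)C[C@H]1OC(C)=O | intermediate
18 | allyltrimethylsilane | C=CC[Si](C)(C)C | starting material
19 | (2S,3R,5S,6S,8R)-8-[(1S)-1-bromopropyl]-6-(tert-butyldimethylsilyloxy)-5-chloro-2-(prop-2-en-1-yl)oxocan-3-yl acetate (6S,7R,9S,10S,12R,13S) | C=CC[C@@H]1O[C@@H]([C@@H](Br)CC)C[C@H](O[Si](C)(C)C(C)(C)C)[C@@H](Cl)C[C@H]1OC(C)=O | intermediate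
20 | (2S,3R,5S,6S,8R)-8-[(1S)-1-bromopropyl]-6-(tert-butyldimethylsilyloxy)-5-chloro-2-(prop-2-en-1-yl)oxocan-3-ol | C=CC[C@@H]1O[C@@H]([C@@H](Br)CC)C[C@H](O[Si](C)(C)C(C)(C)C)[C@@H](Cl)C[C@H]1O | intermediate
21 | (2S,3S,5S,6S,8R)-8-[(1S)-1-bromopropyl]-6-(tert-butyldimethylsilyloxy)-3,5-dichloro-2-(prop-2-en-1-yl)oxocane (6S,7S,9S,10S,12R,13S) | C=CC[C@@H]1O[C@@H]([C@@H](Br)CC)C[C@H](O[Si](C)(C)C(C)(C)C)[C@@H](Cl)C[C@@H]1Cl | intermediate
22 | (E)-but-2-enal (crotonaldehyde) | C/C=C/C=O | starting material
23 | (E)-4-[(2S,3S,5S,6S,8R)-8-[(1S)-1-bromopropyl]-6-(tert-butyldimethylsilyloxy)-3,5-dichlorooxocan-2-yl]but-2-enal | O=C/C=C/C[C@@H]1O[C@@H]([C@@H](Br)CC)C[C@H](O[Si](C)(C)C(C)(C)C)[C@@H](Cl)C[C@@H]1Cl | intermediate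
24 | (2S,3S,5S,6S,8R)-8-[(1S)-1-bromopropyl]-6-(tert-butyldimethylsilyloxy)-3,5-dichloro-2-[(E)-pent-2-en-4-yn-1-yl]oxocane | C#C/C=C/C[C@@H]1O[C@@H]([C@@H](Br)CC)C[C@H](O[Si](C)(C)C(C)(C)C)[C@@H](Cl)C[C@@H]1Cl | intermediate
25 | (2R,4S,5S,7S,8S)-2-[(1S)-1-bromopropyl]-5,7-dichloro-8-[(E)-pent-2-en-4-yn-1-yl]oxocan-4-ol | C#C/C=C/C[C@@H]1O[C@@H]([C@@H](Br)CC)C[C@H](O)[C@@H](Cl)C[C@@H]1Cl | intermediate
26 | (2R,4S,5S,7S,8S)-2-[(1S)-1-bromopropyl]-5,7-dichloro-8-[(E)-pent-2-en-4-yn-1-yl]oxocan-4-yl acetate (6S,7S,9S,10S,12R,13S) | C#C/C=C/C[C@@H]1O[C@@H]([C@@H](Br)CC)C[C@H](OC(C)=O)[C@@H](Cl)C[C@@H]1Cl | target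

## Step count and least certain steps

Total: 19 steps. Longest linear sequence: 19 steps from 1 (3, 5, 18 and 22 enter as purchased materials).

**Step 6 (key step).** The cleavage itself should be reliable. What is most likely to go wrong is incomplete reduction of the peroxidic intermediates, or degradation of the product during work-up: base- or silica-promoted E1cB expulsion of the C12 carboxylate from the β-acyloxy ketone, and epimerisation at C9. Fallback: it sets out from 8 and avoids ozone and peroxides altogether. Dihydroxylation of the enol ether (OsO4 cat., N-methylmorpholine N-oxide, acetone/water), expected anti to the silyloxy group, would give the cis-6,10-diol (C6 hemiketal) F1. Glycol cleavage with Pb(OAc)4 (CH2Cl2, 0 °C) would then break the same C6–C10 bond and return to the route at 10.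

**Step 3.** The risk is insufficient enantioselection with an alkene that carries two alkyl groups, along with competing bromination at the dione carbon or 6-endo closure. Fallback: it sets out from 4. Cyclisation with NBS and an achiral Lewis base (Ph3P=S) would give 6 together with its enantiomer, the (12S,13R)-bromoether F2, the anti addition being stereospecific. The reagent-controlled reduction of step 4 would convert both into 9R carbinols, 7 and the (9R,12S,13R)-alcohol F3. After silylation as in step 5 the (9R,12S,13R)-silyl ether F4 is a diastereomer of 8 and would be removed by chromatography; the route is rejoined at 8.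

**Step 4.** A vinylogous ester is a poor electrophile, so slow reduction, competing hydroboration of the enol ether and weak face control are all possible, and the product can ionise at C9 on contact with acid. Fallback: it sets out from 6. i-Bu2AlH (toluene, −78 °C) would reduce the carbonyl without face control to 7 and its C9 epimer, the (9S)-alcohol F5. Silylation as in step 5 would give 8 and the (9S)-silyl ether F6, which are diastereomers and would be separated on base-washed silica; the route is rejoined at 8.

**Step 7.** Face selectivity on a flexible eight-membered ring may be poor or reversed, and a basic hydride can enolise the ketone toward C11 and expel the C12 carboxylate. Fallback: it sets out from 10. If the reduction gives mainly the (10R)-alcohol F7, Mitsunobu inversion with chloroacetic acid (PPh3, diisopropyl azodicarboxylate, toluene, 0 °C) would give the (10S)-chloroacetate F8. Selective cleavage with thiourea/NaHCO3 (EtOH) would return to the route at 11.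

**Step 10.** The free C9 hydroxyl is γ to the lactone carbonyl, so acyl transfer with ring contraction to a five-membered lactone can compete with activation. Elimination toward C8 and participation of the lactone carbonyl oxygen at C9 are further escape routes at 60 °C. Fallback: it sets out from 13. Sulfonylation at 0 °C (ClCH2SO2Cl, pyridine, CH2Cl2) would give the C9 chloromethanesulfonate F9, which is isolated. Displacement with LiCl in DMF at room temperature, with inversion, would return to the route at 14.

**Step 11.** The oxidant may approach the enolate from the wrong face, since neither neighbouring stereocentre is adjacent to C7, and the enolate may displace the C9 chloride to form a cyclopropane if it is allowed to warm. Fallback: it sets out from 14. If the (7S)-alcohol F10 is the main product, Mitsunobu inversion with chloroacetic acid (PPh3, diisopropyl azodicarboxylate) would give the (7R)-chloroacetate F11; α-hydroxy lactones are good substrates for this. Cleavage with thiourea/NaHCO3 would return to the route at 15.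

## Further compounds

F1 | step 6 | (9R,12R,13S)-6,10-dihydroxy-9-(triethylsilyloxy)-12-(1-bromopropyl)hexahydrocyclopenta[b]furan (cis-diol anti to the silyloxy group; C6 hemiketal) | O1[C@@H]([C@@H](Br)CC)C[C@@]2(O)[C@]1(O)CC[C@H]2O[Si](CC)(CC)CC
F2 | step 3 | (2S)-2-[(1R)-1-bromopropyl]-2,3,5,6-tetrahydro-4H-cyclopenta[b]furan-4-one (enantiomer of 6) | O1[C@H]([C@H](Br)CC)CC2=C1CCC2=O
F3 | step 3 | (2S,4R)-2-[(1R)-1-bromopropyl]-3,4,5,6-tetrahydro-2H-cyclopenta[b]furan-4-ol (9R,12S,13R) | O1[C@H]([C@H](Br)CC)CC2=C1CC[C@H]2O
F4 | step 3 | (2S,4R)-2-[(1R)-1-bromopropyl]-4-(triethylsilyloxy)-3,4,5,6-tetrahydro-2H-cyclopenta[b]furan (9R,12S,13R) | O1[C@H]([C@H](Br)CC)CC2=C1CC[C@H]2O[Si](CC)(CC)CC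
F5 | step 4 | (2R,4S)-2-[(1S)-1-bromopropyl]-3,4,5,6-tetrahydro-2H-cyclopenta[b]furan-4-ol (9S,12R,13S) | O1[C@@H]([C@@H](Br)CC)CC2=C1CC[C@@H]2O
F6 | step 4 | (2R,4S)-2-[(1S)-1-bromopropyl]-4-(triethylsilyloxy)-3,4,5,6-tetrahydro-2H-cyclopenta[b]furan (9S,12R,13S) | O1[C@@H]([C@@H](Br)CC)CC2=C1CC[C@@H]2O[Si](CC)(CC)CC
F7 | step 7 | (5R,6R,8R)-8-[(1S)-1-bromopropyl]-6-hydroxy-5-(triethylsilyloxy)oxocan-2-one (10R epimer of 11) | O=C1CC[C@@H](O[Si](CC)(CC)CC)[C@H](O)C[C@H]([C@@H](Br)CC)O1
F8 | step 7 | (5R,6S,8R)-8-[(1S)-1-bromopropyl]-2-oxo-5-(triethylsilyloxy)oxocan-6-yl chloroacetate | O=C1CC[C@@H](O[Si](CC)(CC)CC)[C@@H](OC(=O)CCl)C[C@H]([C@@H](Br)CC)O1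
F9 | step 10 | (5R,6S,8R)-8-[(1S)-1-bromopropyl]-6-(tert-butyldimethylsilyloxy)-2-oxooxocan-5-yl chloromethanesulfonate | O=C1CC[C@@H](OS(=O)(=O)CCl)[C@@H](O[Si](C)(C)C(C)(C)C)C[C@H]([C@@H](Br)CC)O1
F10 | step 11 | (3S,5S,6S,8R)-8-[(1S)-1-bromopropyl]-6-(tert-butyldimethylsilyloxy)-5-chloro-3-hydroxyoxocan-2-one (7S epimer of 15) | O=C1[C@@H](O)C[C@H](Cl)[C@@H](O[Si](C)(C)C(C)(C)C)C[C@H]([C@@H](Br)CC)O1
F11 | step 11 | (3R,5S,6S,8R)-8-[(1S)-1-bromopropyl]-6-(tert-butyldimethylsilyloxy)-5-chloro-2-oxooxocan-3-yl chloroacetate | O=C1[C@H](OC(=O)CCl)C[C@H](Cl)[C@@H](O[Si](C)(C)C(C)(C)C)C[C@H]([C@@H](Br)CC)O1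
A1 | alternative 1 | 2-[(2S,3S,8R,Z)-3-chloro-8-propanoyl-3,4,7,8-tetrahydro-2H-oxocin-2-yl]ethyl 2,2-dimethylpropanoate | CC(C)(C)C(=O)OCC[C@@H]1O[C@@H](C(=O)CC)C/C=C\C[C@@H]1Cl
A2 | alternative 1 | 2-[(2S,3S)-3-chloro-5-ethenyloxolan-2-yl]ethyl 2,2-dimethylpropanoate (configuration at the vinyl-bearing carbon left open) | CC(C)(C)C(=O)OCC[C@@H]1OC(C=C)C[C@@H]1Cl
A3 | alternative 1 | 1-diazobutan-2-one | CCC(=O)C=[N+]=[N-]
A4 | alternative 2 | (2S,3R,8R)-8-[(1R)-1-(4-methoxybenzyloxy)propyl]-2-(prop-2-en-1-yl)-6-(trimethylsilyloxy)-3,4,7,8-tetrahydro-2H-oxocin-3-yl acetate | C=CC[C@@H]1O[C@@H]([C@H](OCc2ccc(OC)cc2)CC)C/C(O[Si](C)(C)C)=C\C[C@H]1OC(C)=O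
A5 | alternative 2 | cis-fused (3R,8R)-8-acetoxy-3-[(1R)-1-(4-methoxybenzyloxy)propyl]-2-oxabicyclo[4.2.0]octan-5-one (cyclobutane anti to the C3 substituent) | O=C1C[C@H]([C@H](OCc2ccc(OC)cc2)CC)O[C@H]2[C@H](OC(C)=O)C[C@@H]12
A6 | alternative 3 | (8R,Z)-8-[(1R)-1-hydroxypropyl]-3,4,7,8-tetrahydro-2H-oxocin-2-one | O=C1CC/C=C\C[C@H]([C@H](O)CC)O1
A7 | alternative 3 | anti-2-(1-hydroxypropyl)cyclohept-4-en-1-one, racemic; reacting (2R,1′R) enantiomer drawn | O=C1CC/C=C\C[C@@H]1[C@H](O)CC
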